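**Retrosynthetic overview**

- The strategy rests on the spiro carbon C6. In the bromohydrin ring (ring A) it lies between the CMe2 carbon and the carbon bearing the exocyclic methylene; across the chlorohydrin ring (ring B) it stands para (1,4) to the C(CH3)(OH) carbon. Ring B is therefore a para-substituted phenol in disguise, and the crowded C6–CMe2 bond is an ordinary aryl–alkyl bond.
- Disconnections: tertiary chlorohydrin to an α-chloro ketone plus a methyl nucleophile; α-chloro ketone to a spiro enone and then to a spiro cyclohexadienone (copper hydride desymmetrisation); dienone to a phenol carrying a terminal alkyne, by the C6–C(=CH2) bond (gold-catalysed 6-exo-dig dearomative ipso-cyclisation).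
- The acyclic anti bromohydrin comes from an (S)-α-bromo aldehyde (organocatalytic bromination) and an allenylboronate; the aldehyde comes from anisole and 3-methylbut-2-enoic acid by Friedel–Crafts hydroarylation.
- Ring order: ring B is bought as the benzene ring of anisole, ring A is closed onto its ipso carbon in step 11, and ring B is then taken out of the aromatic state and functionalised one arm at a time (steps 12 to 15).

Key step: step 11

Assumption: the absolute sense of the three chiral catalysts (steps 7, 8 and 12) is written as the usual facial models predict; where a pairing proves mismatched, the mirror-image catalyst is the one meant.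

**Route**

Step 1
Reactants: 1 anisole; 2 3-methylbut-2-enoic acid
Product: 3 3-(4-methoxyphenyl)-3-methylbutanoic acid
Conditions: AlCl3 (2.5 equiv), CH2Cl2, 0 °C to rt; aq. HCl
Reagents that add atoms: none
Why: Friedel–Crafts hydroarylation, in which the AlCl3-complexed unsaturated acid behaves as a tertiary carbocation at its β-carbon and the anisole ring attacks it para to the methoxy group for steric reasons, so the crowded aryl–CMe2 bond is made at the outset on a flat arene.

Step 2
Reactants: 3 3-(4-methoxyphenyl)-3-methylbutanoic acid
Product: 4 3-(4-hydroxyphenyl)-3-methylbutanoic acid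
Conditions: 48% aq. HBr, AcOH, reflux
Reagents that add atoms: none
Why: Acidic cleavage of an aryl methyl ether (bromide attacks the methyl group of the protonated ether in an SN2 step), to which the carboxylic acid and the quaternary benzylic carbon are inert.

Step 3
Reactants: 4 3-(4-hydroxyphenyl)-3-methylbutanoic acid
Product: 5 methyl 3-(4-hydroxyphenyl)-3-methylbutanoate
Conditions: MeOH, H2SO4 (cat.), reflux
Reagents that add atoms: methanol, CO
Why: Fischer esterification touches only the carboxylic acid, because a phenol is not etherified by methanol under acid catalysis, and gives a group that hydride reduces cleanly.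

Step 4
Reactants: 5 methyl 3-(4-hydroxyphenyl)-3-methylbutanoate
Product: 6 methyl 3-[4-(tert-butyldimethylsilyloxy)phenyl]-3-methylbutanoate
Conditions: TBSCl, imidazole, DMF, rt
Reagents that add atoms: tert-butyldimethylsilyl chloride, CC(C)(C)[Si](C)(C)Cl
Why: Standard imidazole-mediated silylation of a phenol, which damps the nucleophilicity of the ring and removes the acidic proton before the electrophilic bromination and the organometallic steps.

Step 5
Reactants: 6 methyl 3-[4-(tert-butyldimethylsilyloxy)phenyl]-3-methylbutanoate
Product: 7 3-[4-(tert-butyldimethylsilyloxy)phenyl]-3-methylbutan-1-ol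
Conditions: (i-Bu)2AlH (2.5 equiv), CH2Cl2, −78 to 0 °C; aq. potassium sodium tartrate work-up
Reagents that add atoms: none
Why: Hydride reduction of the ester with (i-Bu)2AlH goes through to the primary alcohol, and the aryl silyl ether is not cleaved by this hydride at low temperature.

Step 6
Reactants: 7 3-[4-(tert-butyldimethylsilyloxy)phenyl]-3-methylbutan-1-ol
Product: 8 3-[4-(tert-butyldimethylsilyloxy)phenyl]-3-methylbutanal
Conditions: Dess–Martin periodinane, CH2Cl2, 0 °C to rt
Reagents that add atoms: none
Why: Dess–Martin oxidation of a primary alcohol stops at the aldehyde under neutral, non-aqueous conditions that leave the aryl silyl ether alone.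

Step 7
Reactants: 8 3-[4-(tert-butyldimethylsilyloxy)phenyl]-3-methylbutanal
Product: 9 (S)-2-bromo-3-[4-(tert-butyldimethylsilyloxy)phenyl]-3-methylbutanal
Conditions: (2R,5R)-2,5-diphenylpyrrolidine (20 mol%), PhCO2H (20 mol%), H2O (2 equiv), 4,4-dibromo-2,6-di-tert-butylcyclohexa-2,5-dien-1-one (1.1 equiv), CH2Cl2/pentane 1:1, −40 °C; cold silica plug, used at once
Reagents that add atoms: 4,4-dibromo-2,6-di-tert-butylcyclohexa-2,5-dien-1-one, CC(C)(C)C1=CC(Br)(Br)C=C(C(C)(C)C)C1=O
Why: Enamine-catalysed enantioselective α-bromination, in which a phenyl group of the C2-symmetric pyrrolidine screens one face of the E-enamine so that the mild Br+ donor is delivered to the other face and sets the bromine-bearing carbon as S, while the adjacent quaternary carbon slows enolisation and so protects this centre afterwards.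

Step 8
Reactants: 9 (S)-2-bromo-3-[4-(tert-butyldimethylsilyloxy)phenyl]-3-methylbutanal; 10 allenylboronic acid pinacol ester
Product: 12 (4R,5S)-5-bromo-6-[4-(tert-butyldimethylsilyloxy)phenyl]-6-methylhept-1-yn-4-ol, via pinacol borate ester 11 (not isolated)
Conditions: 10 (1.5 equiv), (R)-3,3′-bis(2,4,6-triisopropylphenyl)-1,1′-binaphthyl-2,2′-diyl hydrogen phosphate [(R)-TRIP, 10 mol%], 4 Å molecular sieves, toluene, −20 °C; aq. NaHCO3
Reagents that add atoms: none
Why: Chiral phosphoric acid catalysed propargylation with an allenylboronate (SE2′ through a six-membered boron transition state), in which the Cornforth arrangement of the α-bromo aldehyde (C–Br opposed to C=O, attack past the hydrogen) gives the anti bromohydrin and the acid antipode is chosen so that its facial preference coincides, which sets the carbinol carbon as R.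

Step 9
Reactants: 12 (4R,5S)-5-bromo-6-[4-(tert-butyldimethylsilyloxy)phenyl]-6-methylhept-1-yn-4-ol
Product: 13 (4R,5S)-5-bromo-4-(tert-butyldimethylsilyloxy)-6-[4-(tert-butyldimethylsilyloxy)phenyl]-6-methylhept-1-yne
Conditions: TBSOTf, 2,6-lutidine, CH2Cl2, −78 to 0 °C
Reagents that add atoms: tert-butyldimethylsilyl trifluoromethanesulfonate, CC(C)(C)[Si](C)(C)OS(=O)(=O)C(F)(F)F
Why: A silyl triflate with a hindered pyridine base silylates the crowded secondary alcohol without forming an alkoxide, which in this anti bromohydrin would close an epoxide, and the silyl ether later keeps the oxygen from cyclising onto the gold-bound alkyne.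

Step 10
Reactants: 13 (4R,5S)-5-bromo-4-(tert-butyldimethylsilyloxy)-6-[4-(tert-butyldimethylsilyloxy)phenyl]-6-methylhept-1-yne
Product: 14 4-[(3S,4R)-3-bromo-4-(tert-butyldimethylsilyloxy)-2-methylhept-6-yn-2-yl]phenol
Conditions: KHF2 (2.5 equiv), MeOH, rt
Reagents that add atoms: none
Why: Chemoselective desilylation, in which bifluoride cleaves the aryl silyl ether (phenoxide is the better leaving group from silicon) and spares the hindered alkyl silyl ether, while the weakly acidic medium never forms the phenoxide that could expel the neighbouring bromide through aryl participation.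

Step 11
Reactants: 14 4-[(3S,4R)-3-bromo-4-(tert-butyldimethylsilyloxy)-2-methylhept-6-yn-2-yl]phenol
Product: 15 (8S,9R)-8-bromo-9-(tert-butyldimethylsilyloxy)-7,7-dimethyl-11-methylidenespiro[5.5]undeca-1,4-dien-3-one
Conditions: Ph3PAuNTf2 (5 mol%), 4 Å molecular sieves, CH2Cl2 (0.02 M), rt
Reagents that add atoms: none
Why: Cationic monovalent gold binds the terminal alkyne, the phenol ipso carbon (activated by the para hydroxyl) adds to the internal alkyne carbon anti to gold, and the proton of the resulting O-protonated dienone cleaves the vinyl–gold bond, which leaves the exocyclic methylene and the cross-conjugated dienone and returns the catalyst. The closest known reaction type is the gold-catalysed intramolecular ipso-Friedel–Crafts alkenylation (dearomative spirocyclisation) of phenols carrying a terminal alkyne on a para tether, documented mainly for five-membered rings, so the present case is the same reaction with one more tether atom. Ring A closes in the 6-exo-dig mode through the new bond between the future spiro carbon and the methylene-bearing carbon, and ring B is not closed but unmasked from the arene as the dienone. No stereocentre is created, since the spiro carbon carries two identical enone arms at this stage, and the bromine- and silyloxy-bearing carbons are not touched. The selectivity needed is that of site (ipso carbon against ortho carbon and against oxygen): the ipso carbon is para to the hydroxyl and gives a six-membered ring whereas an ortho carbon is meta to it and would give a seven-membered ring, the gem-dimethyl group folds the tether toward the ring, and the silyl ether keeps the secondary oxygen from 5-endo attack on the alkyne. The silver-free, non-basic medium also keeps the secondary bromide from ionising with help from the electron-rich ring.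

Step 12
Reactants: 15 (8S,9R)-8-bromo-9-(tert-butyldimethylsilyloxy)-7,7-dimethyl-11-methylidenespiro[5.5]undeca-1,4-dien-3-one
Product: 17 (6S,8S,9R)-8-bromo-9-(tert-butyldimethylsilyloxy)-7,7-dimethyl-11-methylidenespiro[5.5]undec-1-en-3-one, via silyl dienol ether 16 (not isolated)
Conditions: Cu(OAc)2 (5 mol%), (S,S)-Ph-BPE [1,2-bis((2S,5S)-2,5-diphenylphospholan-1-yl)ethane, 5.5 mol%], (EtO)2MeSiH (1.2 equiv), toluene, −20 °C; then aq. citric acid, THF, 0 °C
Reagents that add atoms: none
Why: Copper hydride asymmetric conjugate reduction used as a desymmetrisation, in which hydrocupration of one enone alkene and silyl transfer give a silyl dienol ether that is no longer an acceptor, so only one alkene is reduced, and the chiral bisphosphine chooses between the two diastereotopic alkenes (hydride to the β-carbon of the arm on the face of ring A opposite to bromine and the silyloxy group), which makes the spiro carbon stereogenic with the S configuration.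

Step 13
Reactants: 17 (6S,8S,9R)-8-bromo-9-(tert-butyldimethylsilyloxy)-7,7-dimethyl-11-methylidenespiro[5.5]undec-1-en-3-one
Product: 18 (6S,8S,9R)-8-bromo-9-(tert-butyldimethylsilyloxy)-3-[dimethyl(phenyl)silyloxy]-7,7-dimethyl-11-methylidenespiro[5.5]undec-2-ene
Conditions: [(Ph3P)CuH]6 (3 mol%), PhMe2SiH (1.3 equiv), toluene, 0 °C to rt; Florisil plug
Reagents that add atoms: dimethylphenylsilane, C[SiH](C)c1ccccc1
Why: Copper hydride 1,4-hydrosilylation of the remaining enone traps the enolate on oxygen, so the enol double bond, and with it the site of the next electrophile, is fixed on the arm that held the enone alkene, and neither the 1,1-disubstituted exocyclic alkene nor the bromide reacts with this soft hydride.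

Step 14
Reactants: 18 (6S,8S,9R)-8-bromo-9-(tert-butyldimethylsilyloxy)-3-[dimethyl(phenyl)silyloxy]-7,7-dimethyl-11-methylidenespiro[5.5]undec-2-ene
Product: 19 (2S,6S,8S,9R)-8-bromo-9-(tert-butyldimethylsilyloxy)-2-chloro-7,7-dimethyl-11-methylidenespiro[5.5]undecan-3-one
Conditions: NCS (1.05 equiv), THF, −78 to 0 °C; then LiCl, DMF, rt (epimer equilibration)
Reagents that add atoms: N-chlorosuccinimide, O=C1CCC(=O)N1Cl
Why: Electrophilic chlorination of a silyl enol ether by NCS takes place only at the enol carbon, and the chloride is expected to settle (directly or through the chloride-exchange equilibration) in the equatorial position cis to the CMe2 carbon, configuration S, because its epimer would stand 1,3-diaxial to the axial methylene-bearing carbon on the spiro centre.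

Step 15
Reactants: 19 (2S,6S,8S,9R)-8-bromo-9-(tert-butyldimethylsilyloxy)-2-chloro-7,7-dimethyl-11-methylidenespiro[5.5]undecan-3-one
Product: 20 (2S,3R,6S,8S,9R)-8-bromo-9-(tert-butyldimethylsilyloxy)-2-chloro-3,7,7-trimethyl-11-methylidenespiro[5.5]undecan-3-ol
Conditions: MeMgBr, CeCl3, THF, −78 °C; cold aq. NH4Cl
Reagents that add atoms: methylmagnesium bromide, C[Mg]Br
Why: 1,2-Addition of a cerium-modified methyl Grignard reagent to the α-chloro ketone, in which the low basicity of the reagent avoids enolisation and methyl should enter along the equatorial trajectory anti to the C–Cl bond (polar Felkin–Anh, also the torsionally favoured path for a small nucleophile beside an equatorial α-substituent), giving the axial hydroxyl cis to chlorine and the R configuration at the carbinol carbon.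

Step 16
Reactants: 20 (2S,3R,6S,8S,9R)-8-bromo-9-(tert-butyldimethylsilyloxy)-2-chloro-3,7,7-trimethyl-11-methylidenespiro[5.5]undecan-3-ol
Product: 21 (2S,3R,6S,8S,9R)-8-bromo-2-chloro-3,7,7-trimethyl-11-methylidenespiro[5.5]undecane-3,9-diol
Conditions: HF·pyridine, pyridine, THF, 0 °C to rt
Reagents that add atoms: none
Why: Fluoride-mediated cleavage of the Si–O bond under buffered acidic conditions frees the hindered secondary alcohol without forming alkoxides, which under basic fluoride conditions could attack the neighbouring carbon–halogen bonds.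

**Compound list**

1 | anisole | COc1ccccc1 | starting material
2 | 3-methylbut-2-enoic acid | CC(C)=CC(=O)O | starting material
3 | 3-(4-methoxyphenyl)-3-methylbutanoic acid | COc1ccc(cc1)C(C)(C)CC(=O)O | intermediate
4 | 3-(4-hydroxyphenyl)-3-methylbutanoic acid | OC(=O)CC(C)(C)c1ccc(O)cc1 | intermediate
5 | methyl 3-(4-hydroxyphenyl)-3-methylbutanoate | COC(=O)CC(C)(C)c1ccc(O)cc1 | intermediate
6 | methyl 3-[4-(tert-butyldimethylsilyloxy)phenyl]-3-methylbutanoate | COC(=O)CC(C)(C)c1ccc(O[Si](C)(C)C(C)(C)C)cc1 | intermediate
7 | 3-[4-(tert-butyldimethylsilyloxy)phenyl]-3-methylbutan-1-ol | OCCC(C)(C)c1ccc(O[Si](C)(C)C(C)(C)C)cc1 | intermediate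
8 | 3-[4-(tert-butyldimethylsilyloxy)phenyl]-3-methylbutanal | O=CCC(C)(C)c1ccc(O[Si](C)(C)C(C)(C)C)cc1 | intermediate
9 | (S)-2-bromo-3-[4-(tert-butyldimethylsilyloxy)phenyl]-3-methylbutanal | O=C[C@@H](Br)C(C)(C)c1ccc(O[Si](C)(C)C(C)(C)C)cc1 | intermediate
10 | allenylboronic acid pinacol ester | C=C=CB1OC(C)(C)C(C)(C)O1 | starting material
11 | pinacol borate ester of 12 (boron on the C4 oxygen; 4R,5S) | C#CC[C@@H](OB1OC(C)(C)C(C)(C)O1)[C@@H](Br)C(C)(C)c1ccc(O[Si](C)(C)C(C)(C)C)cc1 | intermediate
12 | (4R,5S)-5-bromo-6-[4-(tert-butyldimethylsilyloxy)phenyl]-6-methylhept-1-yn-4-ol | C#CC[C@@H](O)[C@@H](Br)C(C)(C)c1ccc(O[Si](C)(C)C(C)(C)C)cc1 | intermediate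
13 | (4R,5S)-5-bromo-4-(tert-butyldimethylsilyloxy)-6-[4-(tert-butyldimethylsilyloxy)phenyl]-6-methylhept-1-yne | C#CC[C@@H](O[Si](C)(C)C(C)(C)C)[C@@H](Br)C(C)(C)c1ccc(O[Si](C)(C)C(C)(C)C)cc1 | intermediate
14 | 4-[(3S,4R)-3-bromo-4-(tert-butyldimethylsilyloxy)-2-methylhept-6-yn-2-yl]phenol | C#CC[C@@H](O[Si](C)(C)C(C)(C)C)[C@@H](Br)C(C)(C)c1ccc(O)cc1 | intermediate
15 | (8S,9R)-8-bromo-9-(tert-butyldimethylsilyloxy)-7,7-dimethyl-11-methylidenespiro[5.5]undeca-1,4-dien-3-one | C=C1C[C@@H](O[Si](C)(C)C(C)(C)C)[C@@H](Br)C(C)(C)C12C=CC(=O)C=C2 | intermediate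
16 | (6S,8S,9R)-8-bromo-9-(tert-butyldimethylsilyloxy)-3-[diethoxy(methyl)silyloxy]-7,7-dimethyl-11-methylidenespiro[5.5]undeca-1,3-diene | C=C1C[C@@H](O[Si](C)(C)C(C)(C)C)[C@@H](Br)C(C)(C)[C@]12CC=C(O[Si](C)(OCC)OCC)C=C2 | intermediate
17 | (6S,8S,9R)-8-bromo-9-(tert-butyldimethylsilyloxy)-7,7-dimethyl-11-methylidenespiro[5.5]undec-1-en-3-one | C=C1C[C@@H](O[Si](C)(C)C(C)(C)C)[C@@H](Br)C(C)(C)[C@]12CCC(=O)C=C2 | intermediate
18 | (6S,8S,9R)-8-bromo-9-(tert-butyldimethylsilyloxy)-3-[dimethyl(phenyl)silyloxy]-7,7-dimethyl-11-methylidenespiro[5.5]undec-2-ene | C=C1C[C@@H](O[Si](C)(C)C(C)(C)C)[C@@H](Br)C(C)(C)[C@]12CCC(O[Si](C)(C)c3ccccc3)=CC2 | intermediate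
19 | (2S,6S,8S,9R)-8-bromo-9-(tert-butyldimethylsilyloxy)-2-chloro-7,7-dimethyl-11-methylidenespiro[5.5]undecan-3-one | C=C1C[C@@H](O[Si](C)(C)C(C)(C)C)[C@@H](Br)C(C)(C)[C@]12CCC(=O)[C@@H](Cl)C2 | intermediate
20 | (2S,3R,6S,8S,9R)-8-bromo-9-(tert-butyldimethylsilyloxy)-2-chloro-3,7,7-trimethyl-11-methylidenespiro[5.5]undecan-3-ol | C=C1C[C@@H](O[Si](C)(C)C(C)(C)C)[C@@H](Br)C(C)(C)[C@]12CC[C@@](C)(O)[C@@H](Cl)C2 | intermediate
21 | (2S,3R,6S,8S,9R)-8-bromo-2-chloro-3,7,7-trimethyl-11-methylidenespiro[5.5]undecane-3,9-diol (CNP0121782.1) | C=C1C[C@@H](O)[C@@H](Br)C(C)(C)[C@]12CC[C@@](C)(O)[C@@H](Cl)C2 | target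

**Step count**

Total step count: 16. Longest linear sequence: 16 steps (from 1 and 2 to 21; 10 is bought).

**Steps most likely to fail**

1. Step 11 (gold cyclisation). The ipso carbon may not close the six-membered ring fast enough next to the quaternary carbon, so that hydration of the gold-bound alkyne, attack through an ortho carbon, or ring-assisted loss of bromide take over.
 Fallback, setting out from 3 and returning at 17 (it thereby also replaces step 12): the same bond between the spiro carbon and the methylene-bearing carbon is closed by a 6-exo-trig Heck reaction onto a ring B that is not aromatic.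
 - Acid 3 is reduced with LiAlH4 in THF to 3-(4-methoxyphenyl)-3-methylbutan-1-ol F1.
 - Birch reduction (Li, liquid NH3, THF, t-BuOH, −78 °C), carried out before any bromine is present, gives the enol ether 3-(4-methoxycyclohexa-1,4-dien-1-yl)-3-methylbutan-1-ol F2.
 - Exchange with ethylene glycol (pyridinium tosylate, rt) gives the β,γ-unsaturated ketal 3-(1,4-dioxaspiro[4.5]dec-7-en-8-yl)-3-methylbutan-1-ol F3, whose ring alkene ends at the future spiro carbon.
 - Dess–Martin oxidation gives 3-(1,4-dioxaspiro[4.5]dec-7-en-8-yl)-3-methylbutanal F4.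
 - Bromination as in step 7 gives (S)-2-bromo-3-(1,4-dioxaspiro[4.5]dec-7-en-8-yl)-3-methylbutanal F5.
 - Barbier addition of 2,3-dibromopropene with indium metal in THF/H2O should give, under Cornforth control, the anti bromohydrin (4R,5S)-2,5-dibromo-6-(1,4-dioxaspiro[4.5]dec-7-en-8-yl)-6-methylhept-1-en-4-ol F6.
 - TBSOTf/2,6-lutidine gives its tert-butyldimethylsilyl ether F7.
 - Heck cyclisation (Pd(OAc)2, PPh3, Et3N, MeCN, 80 °C): zerovalent palladium inserts into the vinyl C–Br bond only, the vinylpalladium adds to the ring alkene at the carbon that carries the tether, and β-hydride elimination toward the ketal side gives the spiro diene ketal F8.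
 - Pyridinium tosylate in wet acetone then frees enone 17.
 - Weak point: the configuration of the spiro carbon would rest on the facial selectivity of the carbopalladation; a chiral bisphosphine on palladium (BINAP) is the lever if substrate control is weak.

2. Step 12 (copper hydride desymmetrisation). The catalyst may discriminate poorly between the two diastereotopic enone alkenes (low selectivity at the spiro carbon), or both alkenes may be reduced.
 Fallback, setting out from 15 and returning at 19: the choice is moved from the two alkenes to the two α-methylene groups.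
 - Both enone alkenes of 15 are reduced with an achiral copper hydride (Cu(OAc)2, 1,2-bis(diphenylphosphino)benzene, excess (EtO)2MeSiH, t-BuOH, toluene, rt) to the saturated spiro ketone F9, whose spiro carbon is not stereogenic.
 - A chiral lithium amide (lithium (R,R)-bis(1-phenylethyl)amide with Me3SiCl present, THF, −100 °C) removes a proton from only one of the two α-methylene groups and gives the trimethylsilyl enol ether F10, the trimethylsilyl analogue of 18.
 - NCS as in step 14 then gives 19.

3. Step 8 (propargylation). Addition to the hindered α-bromo aldehyde may be slow, which would allow acid-promoted epimerisation at the bromine-bearing carbon, or the catalyst and substrate preferences may oppose each other and erode the anti selectivity.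
 Fallback, setting out from 9 and returning at 12: catalyst control and the boron reagent are given up. A Barbier reaction with propargyl bromide and indium metal in THF/H2O at 0 °C generates an allenylindium reagent that should add quickly and irreversibly, so that the Cornforth bias of the bromo aldehyde alone decides the carbinol centre; the minor epimer would be removed by chromatography at the stage of 12. No new compound is made.

**Further compounds**

F1 | step 11 | 3-(4-methoxyphenyl)-3-methylbutan-1-ol | COc1ccc(cc1)C(C)(C)CCO
F2 | step 11 | 3-(4-methoxycyclohexa-1,4-dien-1-yl)-3-methylbutan-1-ol | COC1=CCC(=CC1)C(C)(C)CCO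
F3 | step 11 | 3-(1,4-dioxaspiro[4.5]dec-7-en-8-yl)-3-methylbutan-1-ol | OCCC(C)(C)C1=CCC2(CC1)OCCO2
F4 | step 11 | 3-(1,4-dioxaspiro[4.5]dec-7-en-8-yl)-3-methylbutanal | O=CCC(C)(C)C1=CCC2(CC1)OCCO2
F5 | step 11 | (S)-2-bromo-3-(1,4-dioxaspiro[4.5]dec-7-en-8-yl)-3-methylbutanal | O=C[C@@H](Br)C(C)(C)C1=CCC2(CC1)OCCO2
F6 | step 11 | (4R,5S)-2,5-dibromo-6-(1,4-dioxaspiro[4.5]dec-7-en-8-yl)-6-methylhept-1-en-4-ol | C=C(Br)C[C@@H](O)[C@@H](Br)C(C)(C)C1=CCC2(CC1)OCCO2
F7 | step 11 | tert-butyldimethylsilyl ether of F6 (4R,5S) | C=C(Br)C[C@@H](O[Si](C)(C)C(C)(C)C)[C@@H](Br)C(C)(C)C1=CCC2(CC1)OCCO2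
F8 | step 11 | ethylene ketal of 17 (spiro diene ketal; 6S,8S,9R) | C=C1C[C@@H](O[Si](C)(C)C(C)(C)C)[C@@H](Br)C(C)(C)[C@]12CCC3(OCCO3)C=C2
F9 | step 12 | (8S,9R)-8-bromo-9-(tert-butyldimethylsilyloxy)-7,7-dimethyl-11-methylidenespiro[5.5]undecan-3-one | C=C1C[C@@H](O[Si](C)(C)C(C)(C)C)[C@@H](Br)C(C)(C)C12CCC(=O)CC2
F10 | step 12 | (6S,8S,9R)-8-bromo-9-(tert-butyldimethylsilyloxy)-7,7-dimethyl-11-methylidene-3-(trimethylsilyloxy)spiro[5.5]undec-2-ene | C=C1C[C@@H](O[Si](C)(C)C(C)(C)C)[C@@H](Br)C(C)(C)[C@]12CCC(O[Si](C)(C)C)=CC2
F0 | step 8 | none | none
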